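**Retrosynthetic overview**
1. Target 9 ⇐ enoate 7 (ester → allylic alcohol) ⇐ aryl ketone 6 (chelation-controlled reduction; C8 dictates C7).
2. Key disconnection: the aryl–C7 bond of 6 ⇒ veratrole (C–H) + enantiopure α-aryloxy acid 3. A stereoretentive Friedel–Crafts acylation desymmetrises C2v-symmetric veratrole in the fragment-joining step. It tolerates the acrylate ester that an aryl-metal reagent would attack, so no protecting groups are needed.
3. Acid 3 ⇐ methyl sinapate + (R)-2-chloropropanoic acid (SN2 with inversion sets C8 = S).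
4. Rings: none is formed; both benzene rings are bought intact.

Assumption: methyl sinapate, (R)-2-chloropropanoic acid and veratrole are purchased, and Zn(BH4)2 is used as a pre-formed ether stock solution.

**Step 1**
Reactants: 1 methyl sinapate [methyl (2E)-3-(4-hydroxy-3,5-dimethoxyphenyl)prop-2-enoate]; 2 (2R)-2-chloropropanoic acid (1.2 equiv)
Product: 3 (2S)-2-{2,6-dimethoxy-4-[(1E)-3-methoxy-3-oxoprop-1-en-1-yl]phenoxy}propanoic acid
Conditions: NaH (2.3 equiv), THF/DMF 4:1, 0 → 60 °C, 12 h; then 1 M HCl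
Reagents that add atoms: none
Why: Williamson ether synthesis (SN2): the sodium phenoxide of 1 displaces chloride from the sodium carboxylate of 2 with inversion, turning the (R)-C–Cl centre into the (S)-C–OAr centre that becomes C8, and the carboxylate form keeps the α-H non-acidic (ee preserved) while the anhydrous medium leaves the methyl cinnamate intact.

**Step 2**
Reactants: 3 (2S)-2-{2,6-dimethoxy-4-[(1E)-3-methoxy-3-oxoprop-1-en-1-yl]phenoxy}propanoic acid; 4 veratrole (1,2-dimethoxybenzene, 3 equiv)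
Product: 6 methyl (2E)-3-(4-{[(2S)-1-(3,4-dimethoxyphenyl)-1-oxopropan-2-yl]oxy}-3,5-dimethoxyphenyl)prop-2-enoate, via mixed trifluoroacetic anhydride 5 (not isolated)
Conditions: TFAA (4 equiv), 85% H3PO4 (1 equiv), CH2Cl2, 0 °C → rt, 2–4 h
Reagents that add atoms: trifluoroacetic anhydride, O=C(OC(=O)C(F)(F)F)C(F)(F)F (its CF3CO group is carried only by intermediate 5 and leaves again as CF3CO2H; product 6 keeps no reagent atoms)
Why: Dehydrative Friedel–Crafts acylation: the acyl trifluoroacetate 5 acylates veratrole para to a methoxy group (positions 4 and 5 are equivalent, so one regioisomer forms and the arene's symmetry is lost), no bond to C8 is touched and no base is present so the S centre is retained, and ring B is protected by its blocked ortho positions and electron-poor acrylate.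

**Step 3**
Reactants: 6 methyl (2E)-3-(4-{[(2S)-1-(3,4-dimethoxyphenyl)-1-oxopropan-2-yl]oxy}-3,5-dimethoxyphenyl)prop-2-enoate
Product: 7 methyl (2E)-3-(4-{[(1R,2S)-1-(3,4-dimethoxyphenyl)-1-hydroxypropan-2-yl]oxy}-3,5-dimethoxyphenyl)prop-2-enoate
Conditions: Zn(BH4)2 (1.5 equiv, 0.3 M in Et2O), Et2O/CH2Cl2, −30 → 0 °C; aq NH4Cl
Reagents that add atoms: none
Why: Chelation-controlled (Cram-chelate) hydride reduction: Zn2+ bridges the ketone and α-aryloxy oxygens, hydride enters anti to the C8 methyl and sets C7 as R, giving the erythro (1R,2S) alcohol (expected dr about 9:1, minor threo isomer removed by chromatography), while the enoate is inert to Zn(BH4)2.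

**Step 4**
Reactants: 7 methyl (2E)-3-(4-{[(1R,2S)-1-(3,4-dimethoxyphenyl)-1-hydroxypropan-2-yl]oxy}-3,5-dimethoxyphenyl)prop-2-enoate
Product: 9 (1R,2S)-1-(3,4-dimethoxyphenyl)-2-{4-[(1E)-3-hydroxyprop-1-en-1-yl]-2,6-dimethoxyphenoxy}propan-1-ol, via enal 8 (not isolated)
Conditions: DIBAL-H (4 equiv, 1 M in toluene), CH2Cl2, −78 °C, 1 h; aq Rochelle salt
Reagents that add atoms: none
Why: DIBAL-H 1,2-reduction of the α,β-unsaturated methyl ester through the enal to the (E)-allylic alcohol (one extra equivalent is consumed by the free secondary OH), with no stereocentre, ether or alkene geometry affected.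

**Compound list**
1 | methyl sinapate, methyl (2E)-3-(4-hydroxy-3,5-dimethoxyphenyl)prop-2-enoate | COC(=O)/C=C/c1cc(OC)c(O)c(OC)c1 | starting material
2 | (2R)-2-chloropropanoic acid | C[C@@H](Cl)C(=O)O | starting material
3 | (2S)-2-{2,6-dimethoxy-4-[(1E)-3-methoxy-3-oxoprop-1-en-1-yl]phenoxy}propanoic acid | C[C@H](Oc1c(OC)cc(/C=C/C(=O)OC)cc1OC)C(=O)O | intermediate
4 | veratrole, 1,2-dimethoxybenzene | COc1ccccc1OC | starting material
5 | (2S)-2-{2,6-dimethoxy-4-[(1E)-3-methoxy-3-oxoprop-1-en-1-yl]phenoxy}propanoic trifluoroacetic anhydride | C[C@H](Oc1c(OC)cc(/C=C/C(=O)OC)cc1OC)C(=O)OC(=O)C(F)(F)F | intermediate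
6 | methyl (2E)-3-(4-{[(2S)-1-(3,4-dimethoxyphenyl)-1-oxopropan-2-yl]oxy}-3,5-dimethoxyphenyl)prop-2-enoate | COc1ccc(C(=O)[C@H](C)Oc2c(OC)cc(/C=C/C(=O)OC)cc2OC)cc1OC | intermediate
7 | methyl (2E)-3-(4-{[(1R,2S)-1-(3,4-dimethoxyphenyl)-1-hydroxypropan-2-yl]oxy}-3,5-dimethoxyphenyl)prop-2-enoate | COc1ccc([C@@H](O)[C@H](C)Oc2c(OC)cc(/C=C/C(=O)OC)cc2OC)cc1OC | intermediate
8 | (2E)-3-(4-{[(1R,2S)-1-(3,4-dimethoxyphenyl)-1-hydroxypropan-2-yl]oxy}-3,5-dimethoxyphenyl)prop-2-enal | COc1ccc([C@@H](O)[C@H](C)Oc2c(OC)cc(/C=C/C=O)cc2OC)cc1OC | intermediate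
9 | (1R,2S)-1-(3,4-dimethoxyphenyl)-2-{4-[(1E)-3-hydroxyprop-1-en-1-yl]-2,6-dimethoxyphenoxy}propan-1-ol | COc1ccc([C@@H](O)[C@H](C)Oc2c(OC)cc(/C=C/CO)cc2OC)cc1OC | target

**Step count and risk**
Total steps: 4. Longest linear sequence: 4 (1 → 3 → 6 → 7 → 9).

Steps most likely to fail, with fallbacks:

Step 2 is the riskiest, through partial racemisation of the α-aryloxy acyl donor or ketone in acid, or competing attack on ring B or the acrylate. The fallback replaces electrophilic aromatic substitution by a base-free acyl cross-coupling. Setting out from 3, EDC·HCl/HOBt and 4-methylbenzenethiol (CH2Cl2, 0 °C) give S-(4-methylphenyl) (2S)-2-{2,6-dimethoxy-4-[(1E)-3-methoxy-3-oxoprop-1-en-1-yl]phenoxy}propanethioate F1. Liebeskind–Srogl coupling of this thioester with (3,4-dimethoxyphenyl)boronic acid (Pd2(dba)3, tri(2-furyl)phosphine, CuTC, THF, 50 °C) comes back to the route at 6.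

Step 1 may suffer a sluggish SN2 with the hindered, acrylate-deactivated 2,6-dimethoxyphenoxide, or ee erosion by chloride exchange on 2. The fallback switches from halide displacement to alcohol activation. Setting out from 1, a Mitsunobu reaction with tert-butyl (R)-lactate (PPh3, DIAD, THF, 0 °C → rt, inversion) gives tert-butyl (2S)-2-{2,6-dimethoxy-4-[(1E)-3-methoxy-3-oxoprop-1-en-1-yl]phenoxy}propanoate F2. TFA/CH2Cl2 at rt then cleaves the tert-butyl ester and comes back to the route at 3.

Step 3 may give a lower dr than hoped if the twisted aryloxy oxygen chelates zinc poorly. The fallback switches from substrate (chelate) control to catalyst control. Setting out from 6, Noyori asymmetric transfer hydrogenation with RuCl[(S,S)-TsDPEN](p-cymene) in HCO2H/Et3N 5:2 at rt delivers hydride in the same spatial sense that gives (S)-1-phenylethanol from acetophenone, which here is the 1R descriptor. It comes back to the route at 7 and makes no new compound (F0).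

**Further compounds**
F1 | step 2 | S-(4-methylphenyl) (2S)-2-{2,6-dimethoxy-4-[(1E)-3-methoxy-3-oxoprop-1-en-1-yl]phenoxy}propanethioate | C[C@H](Oc1c(OC)cc(/C=C/C(=O)OC)cc1OC)C(=O)Sc1ccc(C)cc1
F2 | step 1 | tert-butyl (2S)-2-{2,6-dimethoxy-4-[(1E)-3-methoxy-3-oxoprop-1-en-1-yl]phenoxy}propanoate | C[C@H](Oc1c(OC)cc(/C=C/C(=O)OC)cc1OC)C(=O)OC(C)(C)C
F0 | step 3 | none | none
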